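(The data were computed for an exercise; the scatter is artificial.)

common to all: substrate 0.80 M

|  | partner | free catalyst | remark |
|---|---|---|---|
| alpha | 0.40 equiv | 0.063 mol% | run made earlier |
| zeta | 0.90 equiv | 0.063 mol% | run made earlier |
| eta | 0.60 equiv | 0.13 mol% | run made earlier |
| flask | 0.600 equiv | 0.063 mol% |  |

| run | time / min | target / % | substrate / % |
|---|---|---|---|
| alpha | 1.00 | 22.0 | 78.3 |
| alpha | 2.00 | 27.8 | 73.2 |
| alpha | 3.00 | 29.4 | 70.4 |
| alpha | 4.00 | 30.4 | 69.1 |
| alpha | 5.00 | 31.6 | 68.6 |
| alpha | 6.00 | 31.2 | 68.6 |
| zeta | 0.333 | 13.2 | 86.5 |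
| zeta | 1.00 | 25.6 | 74.6 |
| zeta | 2.00 | 30.2 | 69.5 |
| zeta | 3.00 | 31.0 | 69.2 |
| zeta | 4.00 | 31.1 | 68.9 |
| zeta | 5.00 | 31.3 | 68.4 |
| zeta | 6.00 | 31.7 | 68.3 |
| eta | 0.500 | 32.1 | 67.4 |
| eta | 1.00 | 45.2 | 54.7 |
| eta | 2.00 | 54.2 | 45.1 |
| eta | 3.00 | 57.6 | 42.6 |
| eta | 6.00 | 59.3 | 39.9 |

(standard deviation of a reading: 0.3 percentage points)

- apparent order in partner when 20% of the substrate are converted (percent change of the rate of making target for one percent more partner charged)
- factor on the rate of making target when 20% of the substrate are converted if partner is charged twice over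



1. Slowness came early. Alpha, with 0.40 equiv of partner, and zeta, with 0.90 equiv, both crawled to a stop near 31.4% target, so I read the stop as catalyst wearing out at about 499 turnovers at both partner charges.

2. Eta is the flask's neighbour: it has the same partner charge but 0.13 mol% of catalyst against 0.063 mol%. Its catalyst allowed 64.9%, more than its partner charge, so I took partner, the limiting reagent, to be what held eta at its last reading of 59.3%. The flask's catalyst allows 31.4%, less than its partner charge, so I expected the flask to stop on catalyst.

3. Live catalyst therefore follows conversion x, and I took dx/dt = k(x∞ − x), with k depending on [partner]. Alpha's first reading gives k = 1.20 /min at mean [partner] 0.232 M. Zeta's gives 1.63 /min at 0.667 M.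

4. Through these two points, k = kmax[partner]/(K + [partner]) gives the knee concentration K = 0.158 M: the [partner] where k stands midway to its ceiling.

5. At the asked conversion the flask's [partner] is 0.320 M. One percent more charge raises that by 1.50 percent, so I reckoned an order of 0.496 and a doubling factor of 1.25.

6. The forecast, which called zeta “nearly saturated” and put its own knee at 0.14 M, gave 0.39 (0.25 to 0.55) and 1.18 (1.1 to 1.35), an order lower than mine.

7. The flask gave an order of 0.48 and a factor of 1.23.

    substrate + free catalyst → catalyst intermediate A (k = 130 /M/s)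
    partner + catalyst intermediate A ⇌ catalyst intermediate B (K = 16.0 /M, k = 170 /M/s)
    catalyst intermediate B → free catalyst + target (k = 21.0 /s)
    catalyst intermediate B → spent catalyst (k = 0.0420 /s)

At 0.800 min the flask held 16.8% of its catalyst as catalyst intermediate B and 10.2% as catalyst intermediate A, with [partner] at 0.306 M, twice the knee. I carried the knee to eta, where kmax = 2.02 /min and mean [partner] 0.352 M give k = 1.39 /min. That puts eta's target at 32.5% after 0.500 min, and the reading was 32.1%.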